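Fold the ligand charge and the time into one number, then read the end of each flask from it.

| setting | dawn | spring | Tuesday's | Saturday's | Monday's |
|---|---|---|---|---|---|
| starting complex | 0.061 M | 0.061 M | 0.061 M | 0.061 M | 0.061 M |
| incoming ligand | 0.023 M | 0.13 M | 0.0305 M | 0.0915 M | 0.183 M |
| scavenger | 0.061 M | 0.061 M | 0.0610 M | 0.0610 M | 0.0610 M |
| remark | run made earlier | run made earlier |  |  |  |
| time |  |  | 2.5 h | 2.5 h | 2.5 h |

| run | time / h | complex with one exchanged / % | complex with two exchanged / % |
|---|---|---|---|
| dawn | 0.133 | 2.5 | 0 |
| dawn | 0.417 | 1.6 | 0 |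
| dawn | 0.667 | 3.4 | 0 |
| dawn | 1.00 | 3.1 | 0.6 |
| dawn | 1.50 | 6.8 | 2.0 |
| dawn | 2.00 | 5.6 | 1.7 |
| dawn | 2.50 | 6.9 | 2.0 |
| spring | 0.200 | 5.6 | 1.1 |
| spring | 0.333 | 8.6 | 0 |
| spring | 0.500 | 10.3 | 3.8 |
| spring | 0.667 | 13.1 | 3.9 |
| spring | 1.00 | 15.0 | 9.5 |
| spring | 1.50 | 16.4 | 10.8 |
| spring | 2.50 | 19.0 | 23.3 |

(standard deviation of a reading: 1 percentage point)



- how much complex with one exchanged is there at the end, in percent of the starting complex charged: for each flask in turn (Tuesday's, Saturday's, Monday's)

Read the runs as two consecutive steps, each first order in incoming ligand. At the end of the spring run, the two readings leave a fraction a = 57.7% for starting complex, if no other form holds it, so the spring dose, ln(#1/a) in this reading, is 0.550. The selectivity factor s is the second rate constant over the first. The two-step formula gives complex with one exchanged as (a − a^s)/(s − 1); with a cubed put for a^s, the spring reading gives s = 3.03, a reading with scatter.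

In this reading, complex with one exchanged peaks where its making equals its use, at a dose of ln(s)/(s − 1) = 0.547. The crossing number x is the dose of a flask over that crossing dose, with dose taken as proportional to c(incoming ligand) as charged times time. Spring ended at x = 1.01.

Scaled from spring, Tuesday's has x = 0.236, Saturday's 0.708 and Monday's 1.42. On this reckoning, Saturday's stops short of the crossing and Monday's passes it. The formula gives 9.98%, 18.2% and 18.0%.

One number is tested on the dawn run, which did not enter it. There x = 0.178 gives 8.01%, against a reading of 6.9%, a gap of 1.1 percentage points.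

The forecast gives 10.5%, 19% and 19%, higher than this reckoning, and puts Monday's “just past the maximum of about 20%”.

The flasks give 10.3%, 17.3% and 16.8%, so the forecast is right within the tolerance.

    starting complex + incoming ligand ⇌ leaving ligand + complex with one exchanged (K = 1.02, k = 2.18 M⁻¹ h⁻¹)
    complex with one exchanged + incoming ligand ⇌ leaving ligand + complex with two exchanged (K = 0.559, k = 6.33 M⁻¹ h⁻¹)
    leaving ligand + starting complex ⇌ idle adduct, settled at all times (K = 43.0 M⁻¹)
    scavenger + leaving ligand → scavenged by-product (k = 32.6 M⁻¹ h⁻¹)

Monday's ends with 31.2% of complex with two exchanged, more than Saturday's 13.5%. Saturday's x of 0.708 returns on Monday's flask at 1.25 h, where x is 0.710. Complex with one exchanged stands at 17.3% in Saturday's end and at 16.9% in that Monday's sample.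

Readings and results come from a simulation for substances that don't exist; the scatter is artificial.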